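Position labels C1–C15 use the germacrane numbering of the target: C1 ketone, C2=C3 furanone alkene, C4=C5, C6 lactone carbinol, C7, C8 (O-tigloyl), C9, C10 (quaternary), C11=C13 exo-methylene, C12 lactone C=O, C14 methyl, C15 CH2OH. From the SMILES the target is 6R,7R,8S,10R, with a trans 6,7-lactone, a ring-cis (Z) C4=C5 and an (E)-tiglate.

## Retrosynthetic overview
1. Last step: cut C2–C3, C3–C4 and O–C3. This gives an acyclic (Z)-vinyl iodide / terminal tertiary propargylic alcohol plus CO, so C3 comes from CO. The ten-membered carbocycle and the 3(2H)-furanone close in one pot.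
2. Remove the tiglate and cut C7–C8. The 8-hydroxy α-methylene lactone comes from (R)-3-hydroxy-3-methylpent-4-ynal and a ring-locked butenolide allylboronate (sets C7 and C8).
3. The butenolide boronate comes from a γ-hydroxy ynoate and ICH2Bpin. The ynoate comes from a (Z)-β-iodo enal (from but-2-yne-1,4-diol) and methyl propiolate (sets C6).
4. The aldehyde comes from the Sharpless epoxide of (E)-3-methylpent-2-en-4-yn-1-ol (sets C10).
5. Ring order: γ-lactone first (as a butenolide, step 8), then carbocycle and furanone together (step 11).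

Assumption: the ProPhenol ligand is written as (S,S). If its sense of induction on enal 9 is opposite, the commercial antipode is used and nothing else changes.

## Route

Step 1
Reactants: 1 (E)-3-methylpent-2-en-4-yn-1-ol
Product: 2 [(2S,3S)-3-ethynyl-3-methyloxiran-2-yl]methanol
Conditions: Ti(Oi-Pr)4 (10 mol %), L-(+)-DET (12 mol %), t-BuOOH (2 equiv), 4 Å MS, CH2Cl2, −20 °C
Reagents that add atoms: tert-butyl hydroperoxide, CC(C)(C)OO
Why: Sharpless asymmetric epoxidation of a geraniol-type E-trisubstituted allylic alcohol, in which L-(+)-DET gives the (2S,3S)-epoxide and so fixes the future C10, while the alkyne is inert to Ti/TBHP.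

Step 2
Reactants: 2 [(2S,3S)-3-ethynyl-3-methyloxiran-2-yl]methanol
Product: 3 (3R)-3-methylpent-4-yne-1,3-diol
Conditions: Red-Al (1.5 equiv), THF, −20 → 0 °C; aq Rochelle salt
Reagents that add atoms: none
Why: Hydroxy-directed Red-Al opening of a 2,3-epoxy alcohol, in which the alkoxide-bound hydride attacks the only non-quaternary epoxide carbon (C9) to give the 1,3-diol, the C10–O bond stays intact (C10 = R), and low temperature holds back SN2' reduction and alkyne hydroalumination.

Step 3
Reactants: 3 (3R)-3-methylpent-4-yne-1,3-diol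
Product: 4 (3R)-3-hydroxy-3-methylpent-4-ynal
Conditions: TEMPO (10 mol %), PhI(OAc)2 (1.1 equiv), CH2Cl2, 0 °C → rt; short silica plug, used at once
Reagents that add atoms: none
Why: TEMPO/PhI(OAc)2 oxidation takes only the primary alcohol, stops at the aldehyde and is near neutral, so the β-hydroxy aldehyde does not eliminate and C10 is untouched.

Step 4
Reactants: 5 but-2-yne-1,4-diol
Product: 6 4-[(tert-butyldimethylsilyl)oxy]but-2-yn-1-ol
Conditions: TBSCl (0.33 equiv), imidazole, DMF, 0 °C → rt (5 in threefold excess)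
Reagents that add atoms: tert-butyldimethylsilyl chloride, CC(C)(C)[Si](C)(C)Cl
Why: Statistical monosilylation of a cheap symmetrical diol used in excess, which differentiates the future C15 oxygen from C6.

Step 5
Reactants: 6 4-[(tert-butyldimethylsilyl)oxy]but-2-yn-1-ol
Product: 8 (2Z)-4-[(tert-butyldimethylsilyl)oxy]-3-iodobut-2-en-1-ol, via cyclic sodium alkenylalanate 7 (not isolated)
Conditions: Red-Al (1.5 equiv), THF, 0 °C → rt; then NIS, −78 → 0 °C; aq Rochelle salt
Reagents that add atoms: N-iodosuccinimide, O=C1CCC(=O)N1I; Red-Al, [Na+].COCCO[AlH2-]OCCOC (its atoms are kept only in 7)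
Why: Hydroxy-directed trans-hydroalumination places Al on the distal alkyne carbon in a five-membered alanate, and iodinolysis with retention gives only the Z-iodide, which is the C4=C5 geometry of the target.

Step 6
Reactants: 8 (2Z)-4-[(tert-butyldimethylsilyl)oxy]-3-iodobut-2-en-1-ol
Product: 9 (2Z)-4-[(tert-butyldimethylsilyl)oxy]-3-iodobut-2-enal
Conditions: MnO2 (15 equiv), CH2Cl2, rt, dark
Reagents that add atoms: none
Why: MnO2 allylic oxidation is neutral, so the silyl ether, the C–I bond and the Z geometry survive.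

Step 7
Reactants: 9 (2Z)-4-[(tert-butyldimethylsilyl)oxy]-3-iodobut-2-enal; 10 methyl propiolate
Product: 11 methyl (4R,5Z)-7-[(tert-butyldimethylsilyl)oxy]-4-hydroxy-6-iodohept-5-en-2-ynoate
Conditions: 10 (2.8 equiv), Me2Zn (2.9 equiv), (S,S)-ProPhenol (20 mol %), Ph3P=O (40 mol %), toluene, 4 °C; aq NH4Cl
Reagents that add atoms: none
Why: Dinuclear Zn-ProPhenol asymmetric alkynylation, for which enal plus methyl propiolate is the standard pairing, adds 1,2 and sets C6 (R) by catalyst control, and no Pd is present to touch the vinyl iodide.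

Step 8
Reactants: 11 methyl (4R,5Z)-7-[(tert-butyldimethylsilyl)oxy]-4-hydroxy-6-iodohept-5-en-2-ynoate; 12 2-(iodomethyl)-4,4,5,5-tetramethyl-1,3,2-dioxaborolane
Product: 15 (5S)-5-[(1Z)-3-[(tert-butyldimethylsilyl)oxy]-2-iodoprop-1-en-1-yl]-3-[(4,4,5,5-tetramethyl-1,3,2-dioxaborolan-2-yl)methyl]furan-2(5H)-one, via bis(diisobutylaluminium) vinylalane alkoxide 13 (not isolated), via open-chain hydroxy ester allylboronate 14 (not isolated)
Conditions: DIBAL-H (2.3 equiv), HMPA (2.5 equiv), THF, 0 °C; then 12 (1.3 equiv), 0 °C → rt; aq Rochelle salt, then 10 % citric acid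
Reagents that add atoms: diisobutylaluminium hydride, CC(C)C[AlH]CC(C)C (Al and isobutyl groups are kept only in 13)
Why: Conjugate syn-hydroalumination of the ynoate puts H on C7 and Al on C11 with C6 cis to the ester, attack on boron followed by a Matteson-type 1,2-shift installs CH2Bpin (C13) with retention, and the cis γ-hydroxy ester lactonises on mild acid work-up without touching C6 (same spatial arrangement, now S by CIP).

Step 9
Reactants: 15 butenolide allylboronate (name as in step 8); 4 (3R)-3-hydroxy-3-methylpent-4-ynal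
Product: 17 (4R,5S)-4-[(1S,3R)-1,3-dihydroxy-3-methylpent-4-yn-1-yl]-5-[(1Z)-3-[(tert-butyldimethylsilyl)oxy]-2-iodoprop-1-en-1-yl]-3-methylideneoxolan-2-one, via C8 pinacol borate 16 (not isolated)
Conditions: 4 (1.5 equiv), Sc(OTf)3 (10 mol %), toluene, 0 °C → rt; aq NaHCO3
Reagents that add atoms: none
Why: Lewis-acid-catalysed type-I allylboration of a 2-carboxy allylboronate through a closed chair, in which the ring-locked E-allyl geometry gives the anti C7/C8 relationship, the aldehyde reaches C7 anti to the C6 alkenyl group (trans lactone, 7R,8S), and allyl transposition creates the exo-methylene.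

Step 10
Reactants: 17 hydroxy lactone (name as in step 9); 18 tiglic acid, (2E)-2-methylbut-2-enoic acid
Product: 20 (1S,3R)-1-{(2S,3R)-2-[(1Z)-3-[(tert-butyldimethylsilyl)oxy]-2-iodoprop-1-en-1-yl]-4-methylidene-5-oxooxolan-3-yl}-3-hydroxy-3-methylpent-4-yn-1-yl (2E)-2-methylbut-2-enoate, via tiglic 2,4,6-trichlorobenzoic anhydride 19 (not isolated)
Conditions: 18 (3 equiv), 2,4,6-Cl3C6H2COCl (3 equiv), Et3N, toluene, rt; then 17, DMAP, rt
Reagents that add atoms: 2,4,6-trichlorobenzoyl chloride, O=C(Cl)c1c(Cl)cc(Cl)cc1Cl (its acyl group is kept only in 19)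
Why: Yamaguchi esterification acylates the secondary C8-OH and leaves the tertiary propargylic OH alone, tiglate is the stable E isomer, and no stereocenter is affected.

Step 11
Reactants: 20 seco iodo-alkyne tiglate (name as in step 10)
Product: 24 lychnophorolide B, via macrocyclic ynone 21 (not isolated), via macrocyclic enaminone 22 (not isolated), via 15-O-TBS-lychnophorolide B 23 (not isolated)
Conditions: PdCl2(PPh3)2 (10 mol %), CuI (5 mol %), Et3N (5 equiv), CO (1 atm), THF, 40 °C, 20 added by syringe pump over 16 h (final 1 mM); Ar purge, Et2NH (1.2 equiv), 0 °C, 30 min; then 1 M aq HCl–THF, rt, 4 h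
Reagents that add atoms: carbon monoxide, [C-]#[O+]; water, O; diethylamine, CCNCC (kept only in 22)
Why: Proposed new method: Pd(0) inserts into the Z-vinyl iodide with retention, CO insertion and Cu-acetylide transmetalation/reductive elimination close the ten-membered cross-conjugated ynone 21 (CO-free coupling would need a nine-membered enyne, and pseudo-high dilution suppresses oligomers), the strained ynone takes up Et2NH at C1 much faster than the α-methylene lactone does, and aqueous acid then lets the C10-OH add to the C3 ketone, lose water and hydrolyse the iminium to the 3(2H)-furanone while the primary allylic TBS ether is cleaved; the closest known reaction types are intermolecular carbonylative Sonogashira coupling of iodides with tertiary ethynyl carbinols, amine/acid conversion of 4-hydroxy-2-ynones into 3(2H)-furanones, and carbonylative Stille macrocyclisation, and no stereocenter is made or touched.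

## Compound list
1 | (E)-3-methylpent-2-en-4-yn-1-ol | C#C/C(C)=C/CO | starting material
2 | [(2S,3S)-3-ethynyl-3-methyloxiran-2-yl]methanol | OC[C@@H]1O[C@@]1(C)C#C | intermediate
3 | (3R)-3-methylpent-4-yne-1,3-diol | OCC[C@@](C)(O)C#C | intermediate
4 | (3R)-3-hydroxy-3-methylpent-4-ynal (C8–C10, C14, C1, C2) | O=CC[C@@](C)(O)C#C | intermediate
5 | but-2-yne-1,4-diol | OCC#CCO | starting material
6 | 4-[(tert-butyldimethylsilyl)oxy]but-2-yn-1-ol | OCC#CCO[Si](C)(C)C(C)(C)C | intermediate
7 | sodium 2,2-bis(2-methoxyethoxy)-1,2-oxaluminol-3-ene ate complex bearing CH2OTBS on the Al-bound carbon | [Na+].COCCO[Al-]1(OCCOC)OCC=C1CO[Si](C)(C)C(C)(C)C | intermediate (not isolated)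
8 | (2Z)-4-[(tert-butyldimethylsilyl)oxy]-3-iodobut-2-en-1-ol | OC/C=C(/CO[Si](C)(C)C(C)(C)C)I | intermediate
9 | (2Z)-4-[(tert-butyldimethylsilyl)oxy]-3-iodobut-2-enal | O=C/C=C(/CO[Si](C)(C)C(C)(C)C)I | intermediate
10 | methyl propiolate | C#CC(=O)OC | starting material
11 | methyl (4R,5Z)-7-[(tert-butyldimethylsilyl)oxy]-4-hydroxy-6-iodohept-5-en-2-ynoate | COC(=O)C#C[C@H](O)/C=C(/CO[Si](C)(C)C(C)(C)C)I | intermediate
12 | 2-(iodomethyl)-4,4,5,5-tetramethyl-1,3,2-dioxaborolane | ICB1OC(C)(C)C(C)(C)O1 | starting material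
13 | syn-hydroalumination adduct of 11: C11–Al(i-Bu)2, H on C7, C6 cis to CO2Me, C6–O–Al(i-Bu)2 | COC(=O)/C([Al](CC(C)C)CC(C)C)=C\[C@H](O[Al](CC(C)C)CC(C)C)/C=C(/CO[Si](C)(C)C(C)(C)C)I | intermediate (not isolated)
14 | methyl (2Z,4S,5Z)-7-[(tert-butyldimethylsilyl)oxy]-4-hydroxy-6-iodo-2-[(pinacolboryl)methyl]hepta-2,5-dienoate | COC(=O)/C(CB1OC(C)(C)C(C)(C)O1)=C\[C@H](O)/C=C(/CO[Si](C)(C)C(C)(C)C)I | intermediate (not isolated)
15 | (5S)-5-[(1Z)-3-(TBSO)-2-iodoprop-1-enyl]-3-[(pinacolboryl)methyl]furan-2(5H)-one | O=C1O[C@H](/C=C(/CO[Si](C)(C)C(C)(C)C)I)C=C1CB2OC(C)(C)C(C)(C)O2 | intermediate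
16 | C8-O-pinacol borate of 17 | C=C1C(=O)O[C@H](/C=C(/CO[Si](C)(C)C(C)(C)C)I)[C@H]1[C@@H](OB2OC(C)(C)C(C)(C)O2)C[C@@](C)(O)C#C | intermediate (not isolated)
17 | trans α-methylene lactone with free 8-OH and 10-OH (spatially 6R,7R,8S,10R of the target) | C=C1C(=O)O[C@H](/C=C(/CO[Si](C)(C)C(C)(C)C)I)[C@H]1[C@@H](O)C[C@@](C)(O)C#C | intermediate
18 | tiglic acid | C/C=C(\C)C(=O)O | starting material
19 | tiglic 2,4,6-trichlorobenzoic mixed anhydride | C/C=C(\C)C(=O)OC(=O)c1c(Cl)cc(Cl)cc1Cl | intermediate (not isolated)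
20 | 8-O-tiglate of 17 (seco vinyl iodide / terminal alkyne) | C=C1C(=O)O[C@H](/C=C(/CO[Si](C)(C)C(C)(C)C)I)[C@H]1[C@@H](OC(=O)/C(C)=C/C)C[C@@](C)(O)C#C | intermediate
21 | ten-membered 1-yn-3-one (C1≡C2, C3=O, Z-C4=C5), 10-OH free, 15-OTBS | C=C1C(=O)O[C@@H]2/C=C(/CO[Si](C)(C)C(C)(C)C)C(=O)C#C[C@](C)(O)C[C@H](OC(=O)/C(C)=C/C)[C@@H]12 | intermediate (not isolated)
22 | C1-diethylamino enaminone of 21 (C1=C2 geometry labile, push–pull) | C=C1C(=O)O[C@@H]2/C=C(/CO[Si](C)(C)C(C)(C)C)C(=O)C=C(N(CC)CC)[C@](C)(O)C[C@H](OC(=O)/C(C)=C/C)[C@@H]12 | intermediate (not isolated)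
23 | 15-O-TBS-lychnophorolide B | C=C1C(=O)O[C@@H]2/C=C(/CO[Si](C)(C)C(C)(C)C)C3=CC(=O)[C@@](C)(C[C@H](OC(=O)/C(C)=C/C)[C@@H]12)O3 | intermediate (not isolated)
24 | lychnophorolide B (6R,7R,8S,10R) | C=C1C(=O)O[C@@H]2/C=C(/CO)C3=CC(=O)[C@@](C)(C[C@H](OC(=O)/C(C)=C/C)[C@@H]12)O3 | target

## Step count
- **Total:** 11 steps.
- **Longest linear sequence:** 8 steps (steps 4–11, from but-2-yne-1,4-diol).

## Steps most likely to fail

**Step 11.** The risks are ring strain in the Pd(acyl)(alkynyl) ring closure, oligomerisation, Heck-type capture by the exo-methylene, and amine addition to the lactone. The fallback sets out from 20 and closes the ring at C2–C3 through an sp3-rich chain instead of an alkyne.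
- Markovnikov hydration of the terminal alkyne (Ph3PAuNTf2 cat., wet dioxane) gives the α-hydroxy methyl ketone F1.
- Pd-catalysed alkoxycarbonylation of the vinyl iodide with pentafluorophenol (CO, Et3N) gives the pentafluorophenyl ester F2.
- Soft-enolisation macro-Claisen acylation (MgBr2·OEt2, i-Pr2NEt, CH2Cl2, high dilution) gives the macrocyclic α'-hydroxy-1,3-diketone F3.
- F3 cyclodehydrates with PPTS, and the route is rejoined at 23. The aqueous HCl treatment of step 11 then gives 24.

**Step 8.** The risks are that the α-aluminio enoate fails to engage ICH2Bpin, protodealumination, and E/Z leakage through the allenolate. The fallback sets out from 11 and replaces allylboron chemistry with a Barbier allylation.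
- The same vinylalane 13 is quenched with monomeric formaldehyde. After lactonisation this gives the 3-(hydroxymethyl)butenolide F4.
- Appel bromination (CBr4, PPh3) gives the 3-(bromomethyl)butenolide F5.
- Zinc in THF/aq NH4Cl (or CrCl2 in THF) with aldehyde 4 gives the same ring-locked E-allylmetal, and so the same anti/trans adduct.
- The route is rejoined at 17, bypassing 15 and step 9.

**Step 2.** The risks are SN2' hydride delivery to give an allenol and hydroalumination of the propargylic alkoxide. The fallback sets out from 2 and cleaves the C9–O bond by internal redox instead of external hydride.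
- TEMPO/PhI(OAc)2 oxidation gives the epoxy aldehyde F6.
- NHC-catalysed redox esterification (triazolium salt, i-Pr2NEt, MeOH) opens the epoxide through the Breslow intermediate and gives the β-hydroxy ester F7 with C10 untouched.
- DIBAL-H at −78 °C gives the aldehyde, and the route is rejoined at 4.

## Further compounds
F1 | step 11 | α-hydroxy methyl ketone from hydration of 20 | C=C1C(=O)O[C@H](/C=C(/CO[Si](C)(C)C(C)(C)C)I)[C@H]1[C@@H](OC(=O)/C(C)=C/C)C[C@@](C)(O)C(C)=O
F2 | step 11 | pentafluorophenyl ester (C3 carboxyl on C4) of F1 | C=C1C(=O)O[C@H](/C=C(/CO[Si](C)(C)C(C)(C)C)C(=O)Oc2c(F)c(F)c(F)c(F)c2F)[C@H]1[C@@H](OC(=O)/C(C)=C/C)C[C@@](C)(O)C(C)=O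
F3 | step 11 | macrocyclic 10-hydroxy-1,3-diketone | C=C1C(=O)O[C@@H]2/C=C(/CO[Si](C)(C)C(C)(C)C)C(=O)CC(=O)[C@](C)(O)C[C@H](OC(=O)/C(C)=C/C)[C@@H]12
F4 | step 8 | (5S)-3-(hydroxymethyl)-5-[(1Z)-3-(TBSO)-2-iodoprop-1-enyl]furan-2(5H)-one | O=C1O[C@H](/C=C(/CO[Si](C)(C)C(C)(C)C)I)C=C1CO
F5 | step 8 | (5S)-3-(bromomethyl)-5-[(1Z)-3-(TBSO)-2-iodoprop-1-enyl]furan-2(5H)-one | O=C1O[C@H](/C=C(/CO[Si](C)(C)C(C)(C)C)I)C=C1CBr
F6 | step 2 | (2R,3S)-3-ethynyl-3-methyloxirane-2-carbaldehyde | O=C[C@@H]1O[C@@]1(C)C#C
F7 | step 2 | methyl (3R)-3-hydroxy-3-methylpent-4-ynoate | COC(=O)C[C@@](C)(O)C#C
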